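Ring E, C7' (R), C8' (S) and C9' of the cis-dioxane ring D, with their two C–O bonds anti as in an erythro arylglycerol, are C1', C2, C3 and C4 of (2R,3R)-taxifolin; only C4 needs oxygen in place of its aryl carbon C4a. A Baeyer–Villiger oxidation of a taxifolin 3-acetate (5-O-benzyl, 7,3',4'-tri-O-MOM) inserts that oxygen into C4–C4a in one operation, expanding the pyranone to a seven-membered aryl lactone while C2 and C3 stay untouched. Reduction, oxidative removal of the spent ring and O-arylations at oxygen then give ring D with retention; an Evans aldol and a second O-arylation build trans ring B, and a Wittig reaction adds the enal.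

Key step: step 4

Remark on locants: C7'–C9' are the chain carbons of ring D (C7' carries catechol ring E), C7–C9 those of ring B (C7 carries ring C), ring A carries the enal; taxifolin atoms keep flavonoid numbers; MOM = methoxymethyl, TBS = tert-butyldimethylsilyl.
Assumption: 4-fluoro-3-iodobenzaldehyde, 4-hydroxy-3-iodobenzonitrile and (4R)-4-benzyl-3-(chloroacetyl)-1,3-oxazolidin-2-one are bought as such.

Step 1
Reactants: 1 (+)-taxifolin
Product: 2 7,3',4'-tri-O-MOM-taxifolin
Conditions: MOMCl (3.2 equiv), K2CO3, acetone, 0 °C → rt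
Reagents that add atoms: chloromethyl methyl ether, COCCl
Why: Williamson O-alkylation of the three acidic phenols, while K2CO3 ionises neither the chelated 5-OH nor the 3-OH at this temperature; MOM is used on ring E because, unlike benzyl, it can be removed at the end without hydrogenating the enal.

Step 2
Reactants: 2 7,3',4'-tri-O-MOM-taxifolin
Product: 3 5-O-benzyl-7,3',4'-tri-O-MOM-taxifolin
Conditions: BnBr, K2CO3, DMF, rt → 40 °C
Reagents that add atoms: benzyl bromide, BrCc1ccccc1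
Why: Williamson benzylation of the hydrogen-bonded 5-OH under the more forcing bromide/DMF conditions, the 3-OH staying free; this removes the chelate that deactivates C4=O and later makes the spent ring a 2,4,6-trialkoxyphenol, and with O4' already capped C2 cannot scramble through a quinone methide.

Step 3
Reactants: 3 5-O-benzyl-7,3',4'-tri-O-MOM-taxifolin
Product: 4 3-O-acetyl-5-O-benzyl-7,3',4'-tri-O-MOM-taxifolin
Conditions: Ac2O, pyridine, DMAP (cat.), CH2Cl2, 0 °C → rt
Reagents that add atoms: acetic anhydride, CC(=O)OC(C)=O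
Why: DMAP-catalysed O-acylation of the secondary alcohol; the acetoxy group makes C3 a poor migrating group and the C4 carbonyl more electrophilic for step 4.

Step 4
Reactants: 4 3-O-acetyl-5-O-benzyl-7,3',4'-tri-O-MOM-taxifolin
Product: 5 (3R,4R)-9-(benzyloxy)-4-[3,4-bis(methoxymethoxy)phenyl]-7-(methoxymethoxy)-2-oxo-3,4-dihydro-2H-1,5-benzodioxepin-3-yl acetate
Conditions: urea·H2O2, (CF3CO)2O, Na2HPO4, CH2Cl2, 0 °C → rt
Reagents that add atoms: trifluoroperacetic acid (formed in the flask), OOC(=O)C(F)(F)F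
Why: Trifluoroperacetic acid adds to the C4 carbonyl, made electrophilic by the 3-acetoxy group and the absence of a 5-OH chelate, and in the Criegee perhemiketal the C4–C4a bond shifts to the inner peroxide oxygen as trifluoroacetate leaves. This is a Baeyer–Villiger oxidation of a chroman-4-one with aryl migration, the same reaction type as the peracid (Dakin-type) oxidation of ortho- and para-alkoxyaryl ketones to aryl esters. The seven-membered 1,5-benzodioxepin-2-one ring is not closed by a cyclisation; it arises by ring expansion, the 1,2-shift inserting one oxygen into the six-membered ring and forming the C4–O (later C9'–O) bond. No stereocentre is formed or endangered: the migrating atom is an sp2 aryl carbon and C2 and C3 keep all four of their bonds, so (2R,3R) passes unchanged into (3R,4R) of the lactone. The step needs aryl instead of C3 migration and no oxidation of the arenes: the migrating ring has three oxygen donors (O1 and 5-OBn ortho, 7-OMOM para), C3 is deactivated by its acetoxy group, and solid Na2HPO4 with a limited excess of peracid at 0 °C keeps the medium from becoming acidic towards MOM ethers or hydroxylating the rings.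

Step 5
Reactants: 5 ring-expanded lactone
Product: 6 (2S,3R)-3-[3-(benzyloxy)-2-hydroxy-5-(methoxymethoxy)phenoxy]-3-[3,4-bis(methoxymethoxy)phenyl]propane-1,2-diol
Conditions: LiAlH4, THF, −20 → 0 °C (inverse addition); Rochelle salt work-up
Reagents that add atoms: none
Why: Hydride reduction of the aryl lactone (to C9'H2OH and the phenol) and of the acetate; attack on the activated aryl ester should outrun E1cB loss of the β-aryloxy group, and no bond to C7' or C8' is broken.

Step 6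
Reactants: 6 phenol diol
Product: 7 2-(benzyloxy)-6-{(R)-[3,4-bis(methoxymethoxy)phenyl][(4S)-2,2-dimethyl-1,3-dioxolan-4-yl]methoxy}-4-(methoxymethoxy)phenol
Conditions: 2,2-dimethoxypropane, PPTS (cat.), acetone, rt
Reagents that add atoms: 2,2-dimethoxypropane, COC(C)(C)OC
Why: Acid-catalysed transketalisation gives the acetonide of the only 1,2-diol (O8'/O9'), without a regiochemical choice because O7' is still blocked by the spent aryl ring.

Step 7
Reactants: 7 acetonide phenol
Product: 9 (R)-[3,4-bis(methoxymethoxy)phenyl][(4S)-2,2-dimethyl-1,3-dioxolan-4-yl]methanol, via alkoxyquinone 8 (not isolated)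
Conditions: PhI(OAc)2, MeCN/H2O (5:1), 0 °C; extractive work-up; then NaOMe (cat.), dry MeOH, 0 °C → rt
Reagents that add atoms: none
Why: Oxidative dearomatisation of the 2,4,6-trialkoxyphenol by PhI(OAc)2 gives the alkoxy-1,4-benzoquinone 8, which still holds O7' as a vinylogous ester, and base-catalysed vinylogous transesterification (addition–elimination of methoxide at the alkoxy-bearing quinone carbons, the known alcoholysis of alkoxyquinones) then expels O7' as the alcohol in excess methanol; only aryl C–O bonds break, so C7' keeps its configuration.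

Step 8
Reactants: 9 alcohol with free O7', 10 4-fluoro-3-iodobenzaldehyde
Product: 11 4-{(R)-[3,4-bis(methoxymethoxy)phenyl][(4S)-2,2-dimethyl-1,3-dioxolan-4-yl]methoxy}-3-iodobenzaldehyde
Conditions: NaH, DMF, 0 °C; then 10, 0 °C → rt
Reagents that add atoms: none
Why: Nucleophilic aromatic substitution (SNAr) of the secondary alkoxide at the fluorine para to the formyl group, which puts O7' para to the future C7; the bond forms at oxygen, so C7' is retained, and the acetonide cannot migrate under base.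

Step 9
Reactants: 12 4-hydroxy-3-iodobenzonitrile, 13 (4R)-4-benzyl-3-(chloroacetyl)-1,3-oxazolidin-2-one
Product: 14 4-{2-[(4R)-4-benzyl-2-oxo-1,3-oxazolidin-3-yl]-2-oxoethoxy}-3-iodobenzonitrile
Conditions: K2CO3, acetone, 50 °C
Reagents that add atoms: none
Why: Williamson O-alkylation (SN2) of the acidic phenol by the activated α-chloro imide, giving the aryloxyacetyl imide that carries ring A with O8 para to the nitrile.

Step 10
Reactants: 11 ring C aldehyde, 14 aryloxyacetyl imide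
Product: 16 4-{[(2R,3S)-1-[(4R)-4-benzyl-2-oxo-1,3-oxazolidin-3-yl]-3-hydroxy-3-(3-iodo-4-{(R)-[3,4-bis(methoxymethoxy)phenyl][(4S)-2,2-dimethyl-1,3-dioxolan-4-yl]methoxy}phenyl)-1-oxopropan-2-yl]oxy}-3-iodobenzonitrile, via boron Z-enolate 15 (not isolated)
Conditions: n-Bu2BOTf, Et3N, CH2Cl2, −78 → 0 °C; then 11, −78 → 0 °C; pH 7 buffer, MeOH, H2O2, 0 °C
Reagents that add atoms: none
Why: Evans syn aldol of a glycolate-type imide, in which the Z boron enolate reacts through a Zimmerman–Traxler chair on the face left open by the (4R)-benzyl auxiliary; this sets C8 and C7 together as the (2R,3S) syn adduct, which is (7S,8S) threo once C9 is reduced, and the remote C7'/C8' centres have no say.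

Step 11
Reactants: 16 aldol adduct
Product: 17 4-{[(1S,2S)-1,3-dihydroxy-1-(3-iodo-4-{(R)-[3,4-bis(methoxymethoxy)phenyl][(4S)-2,2-dimethyl-1,3-dioxolan-4-yl]methoxy}phenyl)propan-2-yl]oxy}-3-iodobenzonitrile
Conditions: LiBH4, THF, H2O (1 equiv), 0 °C
Reagents that add atoms: none
Why: Reductive cleavage of the N-acyl oxazolidinone to the primary alcohol C9H2OH, which leaves nitrile, aryl iodides, acetonide and MOM ethers alone and ends the epimerisability of C8.

Step 12
Reactants: 17 1,3-diol acetonide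
Product: 18 4-{[(1S,2S)-1-(4-{[(1R,2S)-1-[3,4-bis(methoxymethoxy)phenyl]-2,3-dihydroxypropyl]oxy}-3-iodophenyl)-1,3-dihydroxypropan-2-yl]oxy}-3-iodobenzonitrile
Conditions: AcOH/H2O/THF (3:1:1), 40 °C
Reagents that add atoms: none
Why: Mild acid hydrolysis of the terminal isopropylidene acetal; the weak acid is chosen so that the aryl MOM ethers stay on and the alkoxybenzylic C7–OH is not ionised.

Step 13
Reactants: 18 tetraol
Product: 19 4-{[(1S,2S)-1-(4-{[(1R,2S)-1-[3,4-bis(methoxymethoxy)phenyl]-3-[(tert-butyldimethylsilyl)oxy]-2-hydroxypropyl]oxy}-3-iodophenyl)-3-[(tert-butyldimethylsilyl)oxy]-1-hydroxypropan-2-yl]oxy}-3-iodobenzonitrile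
Conditions: TBSCl (2.2 equiv), imidazole, CH2Cl2, 0 °C
Reagents that add atoms: tert-butyldimethylsilyl chloride, CC(C)(C)[Si](C)(C)Cl
Why: Selective silylation of the two primary hydroxyls (O9, O9') over the two hindered secondary ones, so that only O8' and O7 remain to attack the aryl iodides.

Step 14
Reactants: 19 bis-silyl diol diiodide
Product: 22 (2S,3S)-3-[(2R,3S)-2-[3,4-bis(methoxymethoxy)phenyl]-3-{[(tert-butyldimethylsilyl)oxy]methyl}-2,3-dihydro-1,4-benzodioxin-6-yl]-2-{[(tert-butyldimethylsilyl)oxy]methyl}-2,3-dihydro-1,4-benzodioxine-6-carbonitrile, via ring-B-closed monoiodide 20 (not isolated), via ring-D-closed monoiodide 21 (not isolated)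
Conditions: CuI (20 mol %), 3,4,7,8-tetramethyl-1,10-phenanthroline, Cs2CO3, toluene, 90 °C
Reagents that add atoms: none
Why: Two intramolecular Ullmann-type copper-catalysed O-arylations of secondary alcohols by ortho-alkoxyaryl iodides, each closing a six-membered ring; both bonds form at oxygen with retention, so erythro C7'/C8' gives cis ring D and threo C7/C8 gives trans ring B.

Step 15
Reactants: 22 bis-benzodioxane nitrile
Product: 24 (2S,3S)-3-[(2R,3S)-2-[3,4-bis(methoxymethoxy)phenyl]-3-{[(tert-butyldimethylsilyl)oxy]methyl}-2,3-dihydro-1,4-benzodioxin-6-yl]-2-{[(tert-butyldimethylsilyl)oxy]methyl}-2,3-dihydro-1,4-benzodioxine-6-carbaldehyde, via N-alumino aldimine 23 (not isolated)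
Conditions: i-Bu2AlH, CH2Cl2, −78 °C; aq. tartaric acid work-up
Reagents that add atoms: water, O
Why: Partial hydride reduction of the aryl nitrile stops at the N-aluminated aldimine, which is hydrolysed to the aldehyde on work-up; silyl ethers, MOM ethers and both dioxane rings are inert at −78 °C.

Step 16
Reactants: 24 ring A aldehyde
Product: 25 (E)-3-[(2S,3S)-3-[(2R,3S)-2-[3,4-bis(methoxymethoxy)phenyl]-3-{[(tert-butyldimethylsilyl)oxy]methyl}-2,3-dihydro-1,4-benzodioxin-6-yl]-2-{[(tert-butyldimethylsilyl)oxy]methyl}-2,3-dihydro-1,4-benzodioxin-6-yl]prop-2-enal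
Conditions: Ph3P=CHCHO (1.3 equiv), toluene, 80 °C
Reagents that add atoms: (triphenylphosphoranylidene)acetaldehyde, O=CC=P(c1ccccc1)(c1ccccc1)c1ccccc1
Why: Wittig olefination with the stabilised formylmethylene ylide should give the (E)-enal, and a small excess of ylide limits a second homologation; no stereocentre is touched.

Step 17
Reactants: 25 protected enal
Product: 26 target, (E)-3-[(2S,3S)-3-[(2R,3S)-2-(3,4-dihydroxyphenyl)-3-(hydroxymethyl)-2,3-dihydro-1,4-benzodioxin-6-yl]-2-(hydroxymethyl)-2,3-dihydro-1,4-benzodioxin-6-yl]prop-2-enal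
Conditions: 2 M aq HCl/THF (1:3), rt → 40 °C
Reagents that add atoms: none
Why: Acid hydrolysis of the two aryl MOM acetals and the two primary silyl ethers, which the enal and the benzodioxane aryl ethers should tolerate; base is avoided once the 4'-OH is free, because a phenoxide could open cis ring D through a quinone methide.

Compound list
1 | (+)-taxifolin, (2R,3R)-2-(3,4-dihydroxyphenyl)-3,5,7-trihydroxychroman-4-one | O[C@H]1C(=O)c2c(O)cc(O)cc2O[C@@H]1c1ccc(O)c(O)c1 | starting material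
2 | (2R,3R)-2-[3,4-bis(methoxymethoxy)phenyl]-3,5-dihydroxy-7-(methoxymethoxy)chroman-4-one | O[C@H]1C(=O)c2c(O)cc(OCOC)cc2O[C@@H]1c1ccc(OCOC)c(OCOC)c1 | intermediate
3 | (2R,3R)-5-(benzyloxy)-2-[3,4-bis(methoxymethoxy)phenyl]-3-hydroxy-7-(methoxymethoxy)chroman-4-one | O[C@H]1C(=O)c2c(OCc3ccccc3)cc(OCOC)cc2O[C@@H]1c1ccc(OCOC)c(OCOC)c1 | intermediate
4 | (2R,3R)-5-(benzyloxy)-2-[3,4-bis(methoxymethoxy)phenyl]-7-(methoxymethoxy)-4-oxochroman-3-yl acetate (key-step precursor) | CC(=O)O[C@H]1C(=O)c2c(OCc3ccccc3)cc(OCOC)cc2O[C@@H]1c1ccc(OCOC)c(OCOC)c1 | intermediate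
5 | (3R,4R)-9-(benzyloxy)-4-[3,4-bis(methoxymethoxy)phenyl]-7-(methoxymethoxy)-2-oxo-3,4-dihydro-2H-1,5-benzodioxepin-3-yl acetate (key-step product) | CC(=O)O[C@H]1C(=O)Oc2c(OCc3ccccc3)cc(OCOC)cc2O[C@@H]1c1ccc(OCOC)c(OCOC)c1 | intermediate
6 | (2S,3R)-3-[3-(benzyloxy)-2-hydroxy-5-(methoxymethoxy)phenoxy]-3-[3,4-bis(methoxymethoxy)phenyl]propane-1,2-diol | OC[C@H](O)[C@H](Oc1cc(OCOC)cc(OCc2ccccc2)c1O)c1ccc(OCOC)c(OCOC)c1 | intermediate
7 | 2-(benzyloxy)-6-{(R)-[3,4-bis(methoxymethoxy)phenyl][(4S)-2,2-dimethyl-1,3-dioxolan-4-yl]methoxy}-4-(methoxymethoxy)phenol | CC1(C)OC[C@@H]([C@H](Oc2cc(OCOC)cc(OCc3ccccc3)c2O)c2ccc(OCOC)c(OCOC)c2)O1 | intermediate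
8 | 2-(benzyloxy)-6-{(R)-[3,4-bis(methoxymethoxy)phenyl][(4S)-2,2-dimethyl-1,3-dioxolan-4-yl]methoxy}cyclohexa-2,5-diene-1,4-dione | CC1(C)OC[C@@H]([C@H](OC2=CC(=O)C=C(OCc3ccccc3)C2=O)c2ccc(OCOC)c(OCOC)c2)O1 | intermediate
9 | (R)-[3,4-bis(methoxymethoxy)phenyl][(4S)-2,2-dimethyl-1,3-dioxolan-4-yl]methanol | CC1(C)OC[C@@H]([C@H](O)c2ccc(OCOC)c(OCOC)c2)O1 | intermediate
10 | 4-fluoro-3-iodobenzaldehyde | O=Cc1ccc(F)c(I)c1 | starting material
11 | 4-{(R)-[3,4-bis(methoxymethoxy)phenyl][(4S)-2,2-dimethyl-1,3-dioxolan-4-yl]methoxy}-3-iodobenzaldehyde | CC1(C)OC[C@@H]([C@H](Oc2ccc(C=O)cc2I)c2ccc(OCOC)c(OCOC)c2)O1 | intermediate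
12 | 4-hydroxy-3-iodobenzonitrile | N#Cc1ccc(O)c(I)c1 | starting material
13 | (4R)-4-benzyl-3-(chloroacetyl)-1,3-oxazolidin-2-one | O=C(CCl)N1[C@H](Cc2ccccc2)COC1=O | starting material
14 | 4-{2-[(4R)-4-benzyl-2-oxo-1,3-oxazolidin-3-yl]-2-oxoethoxy}-3-iodobenzonitrile | N#Cc1ccc(OCC(=O)N2[C@H](Cc3ccccc3)COC2=O)c(I)c1 | intermediate
15 | (Z)-O-dibutylboryl enolate of 14 | N#Cc1ccc(O/C=C(\OB(CCCC)CCCC)N2[C@H](Cc3ccccc3)COC2=O)c(I)c1 | intermediate
16 | Evans syn aldol adduct, (2R,3S)-2-(4-cyano-2-iodophenoxy)-3-hydroxy-3-aryl-propanoyl imide of (4R)-4-benzyloxazolidin-2-one (aryl = ring C of 11) | N#Cc1ccc(O[C@H]([C@@H](O)c2ccc(O[C@H](c3ccc(OCOC)c(OCOC)c3)[C@@H]3COC(C)(C)O3)c(I)c2)C(=O)N2[C@H](Cc3ccccc3)COC2=O)c(I)c1 | intermediate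
17 | (7S,8S)-7,9-diol with O8 on ring A, acetonide intact | N#Cc1ccc(O[C@H]([C@@H](O)c2ccc(O[C@H](c3ccc(OCOC)c(OCOC)c3)[C@@H]3COC(C)(C)O3)c(I)c2)CO)c(I)c1 | intermediate
18 | (7S,8S,7'R,8'S)-tetraol (O7, O9, O8', O9' free) | N#Cc1ccc(O[C@H]([C@@H](O)c2ccc(O[C@H](c3ccc(OCOC)c(OCOC)c3)[C@@H](O)CO)c(I)c2)CO)c(I)c1 | intermediate
19 | 9,9'-bis-O-TBS ether of 18 | N#Cc1ccc(O[C@H]([C@@H](O)c2ccc(O[C@H](c3ccc(OCOC)c(OCOC)c3)[C@@H](O)CO[Si](C)(C)C(C)(C)C)c(I)c2)CO[Si](C)(C)C(C)(C)C)c(I)c1 | intermediate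
20 | monoiodide with trans ring B closed and ring D still open | N#Cc1ccc2c(c1)O[C@@H](c1ccc(O[C@H](c3ccc(OCOC)c(OCOC)c3)[C@@H](O)CO[Si](C)(C)C(C)(C)C)c(I)c1)[C@H](CO[Si](C)(C)C(C)(C)C)O2 | intermediate
21 | monoiodide with cis ring D closed and ring B still open | N#Cc1ccc(O[C@H]([C@@H](O)c2ccc3c(c2)O[C@@H](CO[Si](C)(C)C(C)(C)C)[C@@H](c2ccc(OCOC)c(OCOC)c2)O3)CO[Si](C)(C)C(C)(C)C)c(I)c1 | intermediate
22 | (2S,3S)-3-[(2R,3S)-2-[3,4-bis(methoxymethoxy)phenyl]-3-{[(tert-butyldimethylsilyl)oxy]methyl}-2,3-dihydro-1,4-benzodioxin-6-yl]-2-{[(tert-butyldimethylsilyl)oxy]methyl}-2,3-dihydro-1,4-benzodioxine-6-carbonitrile | N#Cc1ccc2c(c1)O[C@@H](c1ccc3c(c1)O[C@@H](CO[Si](C)(C)C(C)(C)C)[C@@H](c1ccc(OCOC)c(OCOC)c1)O3)[C@H](CO[Si](C)(C)C(C)(C)C)O2 | intermediate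
23 | N-(diisobutylalumanyl) aldimine of 24 | CC(C)C[Al](CC(C)C)N=Cc1ccc2c(c1)O[C@@H](c1ccc3c(c1)O[C@@H](CO[Si](C)(C)C(C)(C)C)[C@@H](c1ccc(OCOC)c(OCOC)c1)O3)[C@H](CO[Si](C)(C)C(C)(C)C)O2 | intermediate
24 | 6-carbaldehyde corresponding to nitrile 22 | O=Cc1ccc2c(c1)O[C@@H](c1ccc3c(c1)O[C@@H](CO[Si](C)(C)C(C)(C)C)[C@@H](c1ccc(OCOC)c(OCOC)c1)O3)[C@H](CO[Si](C)(C)C(C)(C)C)O2 | intermediate
25 | (E)-enal with ring E as bis-MOM ether and O9, O9' as TBS ethers | O=C/C=C/c1ccc2c(c1)O[C@@H](c1ccc3c(c1)O[C@@H](CO[Si](C)(C)C(C)(C)C)[C@@H](c1ccc(OCOC)c(OCOC)c1)O3)[C@H](CO[Si](C)(C)C(C)(C)C)O2 | intermediate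
26 | (E)-3-[(2S,3S)-3-[(2R,3S)-2-(3,4-dihydroxyphenyl)-3-(hydroxymethyl)-2,3-dihydro-1,4-benzodioxin-6-yl]-2-(hydroxymethyl)-2,3-dihydro-1,4-benzodioxin-6-yl]prop-2-enal | O=C/C=C/c1ccc2c(c1)O[C@@H](c1ccc3c(c1)O[C@@H](CO)[C@@H](c1ccc(O)c(O)c1)O3)[C@H](CO)O2 | target

Total steps: 17. Longest linear sequence: 16 (steps 1–8 and 10–17; step 9 is the side branch).

Steps most likely to fail

Step 4. What may go wrong: the peracid adds only slowly to a carbonyl flanked by two ortho oxygen substituents, so that over-oxidation of the electron-rich rings (above all the tetra-oxygenated ring of the product) or acid loss of MOM groups overtakes the aryl shift. The fallback changes the substrate and not only the peracid. It sets out from 2: acetylation of both free hydroxyls (Ac2O, pyridine, DMAP) gives the 3,5-diacetate F1, in which O5 is an acceptor that neither shields nor deactivates C4=O. The weaker, non-acidic mCPBA/NaHCO3 (CH2Cl2, rt) can then bring about the same aryl shift to the 9-acetoxy lactone F2. LiAlH4 gives the catechol triol F3, and 2,2-dimethoxypropane/PPTS the catechol acetonide F4. Ag2O in dry MeOH oxidises the catechol to the alkoxy-ortho-quinone F5, and NaOMe/MeOH exchanges its alkoxy groups; the fallback comes back to the route at 9.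

Step 7. What may go wrong: the alkoxy exchange on the quinone stalls, because traces of hydroxide turn it into a hydroxyquinone anion that no longer undergoes addition–elimination and keeps O7' bound. The fallback sets out from 8, isolated after the first stage, and destroys the quinone ring instead of exchanging on it. Alkaline hydrogen peroxide (H2O2, NaOH, THF/H2O, 0 °C) epoxidises and cleaves alkoxyquinones to small carboxylic acids, oxalic acid among them. The carbon that carries O7' ends as an ester that is saponified in the same medium, and benzyl, MOM and acetonide groups are inert. The fallback comes back to the route at 9; new compounds: none F0.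

Step 14. What may go wrong: one closure lags, and the C7 alkoxide, which sits next to an electron-poor aryloxide, expels ring A by epoxide formation, or the remaining iodide is reduced before the second C–O bond forms. The fallback sets out from 11 and closes the rings one at a time, ring D before any C7 alkoxide exists. AcOH/H2O gives the diol aldehyde F6, and TBSCl/imidazole the primary silyl ether F7. A palladium-catalysed intramolecular etherification (Pd(OAc)2, 2-(di-tert-butylphosphino)-1,1'-binaphthyl, K3PO4, toluene, 70 °C) gives the ring D aldehyde F8. The Evans aldol of F8 with 14 gives the adduct F9, LiBH4 the diol F10, and TBSCl gives 21. A single copper-catalysed closure of ring B then comes back to the route at 22.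

Further compounds
F1 | step 4 | (2R,3R)-2-[3,4-bis(methoxymethoxy)phenyl]-7-(methoxymethoxy)-4-oxochromane-3,5-diyl diacetate | CC(=O)O[C@H]1C(=O)c2c(OC(C)=O)cc(OCOC)cc2O[C@@H]1c1ccc(OCOC)c(OCOC)c1
F2 | step 4 | (3R,4R)-4-[3,4-bis(methoxymethoxy)phenyl]-7-(methoxymethoxy)-2-oxo-3,4-dihydro-2H-1,5-benzodioxepine-3,9-diyl diacetate | CC(=O)O[C@H]1C(=O)Oc2c(OC(C)=O)cc(OCOC)cc2O[C@@H]1c1ccc(OCOC)c(OCOC)c1
F3 | step 4 | 3-{[(1R,2S)-1-[3,4-bis(methoxymethoxy)phenyl]-2,3-dihydroxypropyl]oxy}-5-(methoxymethoxy)benzene-1,2-diol | OC[C@H](O)[C@H](Oc1cc(OCOC)cc(O)c1O)c1ccc(OCOC)c(OCOC)c1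
F4 | step 4 | 3-{(R)-[3,4-bis(methoxymethoxy)phenyl][(4S)-2,2-dimethyl-1,3-dioxolan-4-yl]methoxy}-5-(methoxymethoxy)benzene-1,2-diol | CC1(C)OC[C@@H]([C@H](Oc2cc(OCOC)cc(O)c2O)c2ccc(OCOC)c(OCOC)c2)O1
F5 | step 4 | 3-{(R)-[3,4-bis(methoxymethoxy)phenyl][(4S)-2,2-dimethyl-1,3-dioxolan-4-yl]methoxy}-5-(methoxymethoxy)cyclohexa-3,5-diene-1,2-dione | CC1(C)OC[C@@H]([C@H](OC2=CC(OCOC)=CC(=O)C2=O)c2ccc(OCOC)c(OCOC)c2)O1
F0 | step 7 | none | none
F6 | step 14 | 4-{[(1R,2S)-1-[3,4-bis(methoxymethoxy)phenyl]-2,3-dihydroxypropyl]oxy}-3-iodobenzaldehyde | O=Cc1ccc(O[C@H](c2ccc(OCOC)c(OCOC)c2)[C@@H](O)CO)c(I)c1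
F7 | step 14 | 4-{[(1R,2S)-1-[3,4-bis(methoxymethoxy)phenyl]-3-[(tert-butyldimethylsilyl)oxy]-2-hydroxypropyl]oxy}-3-iodobenzaldehyde | O=Cc1ccc(O[C@H](c2ccc(OCOC)c(OCOC)c2)[C@@H](O)CO[Si](C)(C)C(C)(C)C)c(I)c1
F8 | step 14 | (2R,3S)-2-[3,4-bis(methoxymethoxy)phenyl]-3-{[(tert-butyldimethylsilyl)oxy]methyl}-2,3-dihydro-1,4-benzodioxine-6-carbaldehyde | O=Cc1ccc2c(c1)O[C@@H](CO[Si](C)(C)C(C)(C)C)[C@@H](c1ccc(OCOC)c(OCOC)c1)O2
F9 | step 14 | Evans syn aldol adduct of F8 with 14, (2R,3S)-2-(4-cyano-2-iodophenoxy)-3-hydroxy-3-(ring D benzodioxinyl)propanoyl imide of (4R)-4-benzyloxazolidin-2-one | N#Cc1ccc(O[C@H]([C@@H](O)c2ccc3c(c2)O[C@@H](CO[Si](C)(C)C(C)(C)C)[C@@H](c2ccc(OCOC)c(OCOC)c2)O3)C(=O)N2[C@H](Cc3ccccc3)COC2=O)c(I)c1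
F10 | step 14 | 4-{[(1S,2S)-1-[(2R,3S)-2-[3,4-bis(methoxymethoxy)phenyl]-3-{[(tert-butyldimethylsilyl)oxy]methyl}-2,3-dihydro-1,4-benzodioxin-6-yl]-1,3-dihydroxypropan-2-yl]oxy}-3-iodobenzonitrile | N#Cc1ccc(O[C@H]([C@@H](O)c2ccc3c(c2)O[C@@H](CO[Si](C)(C)C(C)(C)C)[C@@H](c2ccc(OCOC)c(OCOC)c2)O3)CO)c(I)c1
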